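The earlier runs and the new flask are calculated from invented constants, and the scatter is random.

Amounts are told as fractions of the G charged, and the flask below takes a charge lying between those of two earlier runs.

| setting | Tuesday's | Saturday's | flask |
|---|---|---|---|
| G | 0.25 M | 1 M | 0.50 M |
| remark | run made earlier | run made earlier |  |
| time |  |  | 3.0 d |

- Tuesday's (time / d: X / %, Q / %, G / %): 0.333: 7.6, 14.3, 38.1; 0.833: 17.5, 19.0, 31.8; 1.67: 29.8, 17.0, 25.7; 2.50: 39.9, 15.6, 22.3
- Saturday's (time / d: X / %, Q / %, G / %): 0.208: 6.1, 11.0, 40.6; 0.417: 10.6, 16.0, 35.7; 1.04: 20.9, 18.5, 29.8; 2.50: 39.7, 15.3, 22.8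

(standard deviation of a reading: 0.3 percentage points)

- ratio of X to Q at 10 min
- ratio of X to Q at 3.0 d
- which of X and Q there is more of at 3.0 d

- the numbers in the tables scatter by 0.3 percentage points (one standard deviation)
- on the list of suspects stand: G <-> J; G <-> Z; G <-> Q; G <-> X

1. At 2.50 d, X/Q reads 2.56 on Tuesday's run and 2.59 on Saturday's, so the charge number, Tuesday's X/Q over Saturday's at one time, is 0.986, where 1 is the zero of the scale: a split blind to the charge.

2. Q's scatter puts about 1.92% on each ratio, and the gap of the charge number from 1 is smaller than that, so the flask should follow the same fraction curves, with X above Q.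

3. One number is blind to time, though: Tuesday's X/Q climbs from 1.75 at 1.67 d, and a straight extension reckoned here gives 3.04 at 3.0 d.

4. The forecast, holding that “all steps look first order”, gives 0.48 (0.38 to 0.6) at 10 min, 3.1 (2.95 to 3.3) at 3.0 d, and X ahead, its late ratio standing above the extension.

5. The flask gives 0.416 and 3.18, with X at 44.2% and Q at 13.9%, so X leads.

    G ⇌ J (K = 0.870, k = 1.40 h⁻¹)
    G ⇌ Z (K = 0.160, k = 0.128 h⁻¹)
    G ⇌ Q (K = 0.626, k = 0.0577 h⁻¹)
    G ⇌ X (K = 9.00, k = 0.0238 h⁻¹)

6. Between the flask and a neighbour charged with 1.2 M of G, whose X/Q is 3.18 at the same time, the charge number is 1.00, beside the 0.986 of the two runs. In the flask, Q's half-life for going back through G, 0.31 d, is shorter than the 3.0 d, while X's, 11 d, is longer. The flask holds as much X as Q at 0.900 d.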